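**Retrosynthetic overview**
1. The seven-membered dioxepinone (depsidone) ring is made last. Its aryl ester C–O comes from lactonisation and its diaryl ether C–O from palladium-catalysed etherification of ring-B phenol 14 with ring-A triflate 20. The ring-A ketone travels as a dioxolane.
2. The oxane and isochromanone rings of the spiroketal close together, under acid, from δ-hydroxy ketone 10 and its ortho ester. C-6' comes from an enzymatic methyl ketone reduction and then fixes the spiro carbon C-3 thermodynamically.
3. Enabling feature: in the oxane ring the ketal carbon (C-3 = C-2') and the carbinol carbon C-6' stand 1,5 to each other across three unsubstituted CH2 groups. Excising C-3'/C-4' as ethylene, with C-6' raised to the ketone level, leaves ArCH2–CO–CH2–CO–CH3. Its chelated enol is a (2+2) chromophore, so a de Mayo photocycloaddition/retro-aldol (temporary cyclobutanol) inserts ethylene in one operation.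
4. Both arenes come from orsellinic acid building blocks by lateral lithiation and Weinreb acylation. O-5 of ring B enters by bromination, borylation and oxidation.
5. Ring order: temporary cyclobutane (made and opened in step 5), oxane plus isochromanone (step 7), dioxepinone (step 16).

Key step: step 5

Assumption: locants follow spiro[isochromane-3,2'-oxane] numbering (C-1 lactone carbonyl, C-3 spiro carbon, C-4 benzylic CH2, primed locants for the oxane). Chair analysis shows the target's (3S,6'R) isomer to be the one with the lactone oxygen axial and the methyl group equatorial, so it is taken to be the thermodynamic spiroketal.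

Step 1
Reactants: 1 methyl 2,4-dihydroxy-6-methylbenzoate (methyl orsellinate)
Product: 2 methyl 2,4-bis(benzyloxy)-6-methylbenzoate
Conditions: BnBr (2.5 equiv), K2CO3, DMF, 60 °C
Reagents that add atoms: benzyl bromide, BrCc1ccccc1
Why: Williamson ether synthesis in which excess base and heat also alkylate the chelated 2-OH; benzyl is chosen because all benzyl groups of the route fall together in step 15.

Step 2
Reactants: 3 ethyl 2-(2-methyl-1,3-dioxolan-2-yl)acetate (ethyl acetoacetate ethylene ketal)
Product: 4 N-methoxy-N-methyl-2-(2-methyl-1,3-dioxolan-2-yl)acetamide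
Conditions: MeNH(OMe)·HCl, iPrMgCl, THF, −20 °C
Reagents that add atoms: N,O-dimethylhydroxylamine hydrochloride, CNOC.Cl
Why: Weinreb amide synthesis by aminolysis of the ester with the magnesium amide; the ketal keeps the future methyl ketone silent, and the amide α-protons are far less acidic than those of the ester.

Step 3
Reactants: 2 methyl 2,4-bis(benzyloxy)-6-methylbenzoate; 4 N-methoxy-N-methyl-2-(2-methyl-1,3-dioxolan-2-yl)acetamide
Product: 5 methyl 2,4-bis(benzyloxy)-6-[3-(2-methyl-1,3-dioxolan-2-yl)-2-oxopropyl]benzoate
Conditions: LiN(iPr)2 (1.1 equiv), THF, −78 °C; 4; then AcOH, −78 °C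
Reagents that add atoms: none
Why: Lateral (benzylic) lithiation of an ortho-toluate followed by Weinreb ketone synthesis, in which the chelated adduct prevents over-addition and releases the acidic ketone only at the quench.

Step 4
Reactants: 5 methyl 2,4-bis(benzyloxy)-6-[3-(2-methyl-1,3-dioxolan-2-yl)-2-oxopropyl]benzoate
Product: 6 methyl 2,4-bis(benzyloxy)-6-(2,4-dioxopentyl)benzoate
Conditions: 1 M HCl, THF, 23 °C
Reagents that add atoms: water, O
Why: Acid-catalysed ketal hydrolysis under mild conditions should free the β-diketone (largely as its chelated enol) without the isocoumarin or naphthol closures, which need strong acid or base.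

Step 5
Reactants: 6 methyl 2,4-bis(benzyloxy)-6-(2,4-dioxopentyl)benzoate; 7 ethylene
Product: 9 methyl 2,4-bis(benzyloxy)-6-(2,6-dioxoheptyl)benzoate, via acetylcyclobutanol 8 (not isolated)
Conditions: C2H4 (5 bar), MeCN, hν (λ > 300 nm, Pyrex), 5 °C
Reagents that add atoms: none
Why: Excitation of the hydrogen-bonded enol of 6, the only enone-type chromophore present, gives a triplet that adds ethylene stepwise through a 1,4-biradical across the enol C=C, so that one ethylene carbon bonds to the hydroxyl-bearing carbon carrying the arylmethyl group (the later spiro carbon C-3) and the other to the acetyl-bearing CH (the later C-5'), closing the temporary cyclobutane of 8 in a (2+2) mode. The strained β-hydroxy ketone 8 then undergoes spontaneous retro-aldol cleavage of the former enol bond, which removes the four-membered ring again and leaves ethylene inserted as C-3'–C-4' of the 1,5-diketone 9. This is the de Mayo reaction, whose closest precedent is the photoaddition of acetylacetone-type β-diketones to simple unactivated alkenes, and enone–ethylene (2+2) photocycloadditions are routine. The two stereocentres of 8 are erased in the fragmentation, so no stereocontrol is needed here, and C-6' and C-3 are set in steps 6 and 7. Ethylene is symmetrical, so no head-to-head or head-to-tail question arises, and the tautomeric chelated enol can only drain into the same diketone 9. Chemoselectivity rests on the long-wavelength cut-off (benzoate and benzyl ethers should not be cleaved above 300 nm), on the neutral medium (no Dieckmann or aldol closure of 6 or 9) and on the large excess of ethylene, which should outrun non-productive decay of the excited enol.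

Step 6
Reactants: 9 methyl 2,4-bis(benzyloxy)-6-(2,6-dioxoheptyl)benzoate
Product: 10 methyl 2,4-bis(benzyloxy)-6-[(6R)-6-hydroxy-2-oxoheptyl]benzoate
Conditions: alcohol dehydrogenase from Lactobacillus brevis, NADP+ (cat.), iPrOH (15 vol %), MgCl2 (1 mM), phosphate buffer pH 7, MTBE second phase, 30 °C
Reagents that add atoms: none
Why: Biocatalytic ketone reduction by an anti-Prelog alcohol dehydrogenase, which converts methyl ketones into (R)-2-alkanols and so sets C-6' as R under enzyme control, while the benzylic ketone with two large flanking groups should not fit the small-group pocket.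

Step 7
Reactants: 10 methyl 2,4-bis(benzyloxy)-6-[(6R)-6-hydroxy-2-oxoheptyl]benzoate
Product: 11 (3S,6'R)-6,8-bis(benzyloxy)-6'-methyl-3',4',5',6'-tetrahydrospiro[isochromane-3,2'-pyran]-1-one
Conditions: CSA (20 mol %), 4 Å MS, toluene, 80 °C
Reagents that add atoms: none
Why: Acid-catalysed spiroketalisation with lactonisation, in which the cyclic hemiketal form ionises, the neighbouring ester carbonyl captures the oxocarbenium ion and methanol is lost; because the process is reversible, C-3 should settle as S under thermodynamic control by C-6' (lactone oxygen axial through the anomeric effect, methyl equatorial).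

Step 8
Reactants: 11 (3S,6'R)-6,8-bis(benzyloxy)-6'-methyl-3',4',5',6'-tetrahydrospiro[isochromane-3,2'-pyran]-1-one
Product: 12 (3S,6'R)-6,8-bis(benzyloxy)-5-bromo-6'-methyl-3',4',5',6'-tetrahydrospiro[isochromane-3,2'-pyran]-1-one
Conditions: NBS (1.05 equiv), MeCN, 0 °C, dark
Reagents that add atoms: N-bromosuccinimide, O=C1CCC(=O)N1Br
Why: Electrophilic aromatic bromination, which in resorcinol diethers prefers the ortho/para site (C-5) over the position flanked by both alkoxy groups (C-7); it is placed after the photochemical step so that no C–Br bond is irradiated.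

Step 9
Reactants: 12 (3S,6'R)-6,8-bis(benzyloxy)-5-bromo-6'-methyl-3',4',5',6'-tetrahydrospiro[isochromane-3,2'-pyran]-1-one
Product: 14 (3S,6'R)-6,8-bis(benzyloxy)-5-hydroxy-6'-methyl-3',4',5',6'-tetrahydrospiro[isochromane-3,2'-pyran]-1-one, via aryl pinacol boronate 13 (not isolated)
Conditions: HBpin, Et3N, PdCl2(MeCN)2 (3 mol %), SPhos, dioxane, 80 °C; then H2O2 (30 % aq.), phosphate buffer pH 7.5, THF, 0 °C
Reagents that add atoms: pinacolborane, B1OC(C)(C)C(C)(C)O1 (atoms in 13 only); hydrogen peroxide, OO
Why: Miyaura-type borylation with a bulky biaryl phosphine suited to di-ortho-substituted bromides, followed by boronate oxidation (1,2-aryl shift to oxygen) at near-neutral pH, which should spare the lactone ketal.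

Step 10
Reactants: 15 2-hydroxy-4-methoxy-6-methylbenzoic acid (everninic acid)
Product: 16 benzyl 2-hydroxy-4-methoxy-6-methylbenzoate
Conditions: BnBr (1.05 equiv), KHCO3, DMF, 40 °C
Reagents that add atoms: benzyl bromide, BrCc1ccccc1
Why: SN2 alkylation of the carboxylate with a base too weak to deprotonate the chelated phenol, giving an ester that is later removed by hydrogenolysis.

Step 11
Reactants: 16 benzyl 2-hydroxy-4-methoxy-6-methylbenzoate; 17 N-methoxy-N-methylhexanamide
Product: 18 benzyl 2-hydroxy-4-methoxy-6-(2-oxoheptyl)benzoate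
Conditions: LiN(iPr)2 (2.3 equiv), THF, −78 °C; 17; then AcOH, −78 °C
Reagents that add atoms: none
Why: Lateral lithiation of the 6-methylsalicylate (phenoxide plus benzylic deprotonation) and Weinreb ketone synthesis, with a cold acidic quench to avoid enol lactonisation to the isocoumarin.

Step 12
Reactants: 18 benzyl 2-hydroxy-4-methoxy-6-(2-oxoheptyl)benzoate
Product: 19 benzyl 2-hydroxy-4-methoxy-6-[(2-pentyl-1,3-dioxolan-2-yl)methyl]benzoate
Conditions: (TMSOCH2)2, TMSOTf (10 mol %), CH2Cl2, −78 to −20 °C
Reagents that add atoms: 1,2-bis(trimethylsilyloxy)ethane, C[Si](C)(C)OCCO[Si](C)(C)C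
Why: Aprotic ketalisation with the bis-silylated glycol, driven by disiloxane formation, works at low temperature where the keto ester cannot cyclise; the ketal is needed because a free 2-oxoalkyl group would capture any activated ring-A carboxyl.

Step 13
Reactants: 19 benzyl 2-hydroxy-4-methoxy-6-[(2-pentyl-1,3-dioxolan-2-yl)methyl]benzoate
Product: 20 benzyl 4-methoxy-2-[(2-pentyl-1,3-dioxolan-2-yl)methyl]-6-(trifluoromethylsulfonyloxy)benzoate
Conditions: Tf2O, pyridine, CH2Cl2, 0 °C
Reagents that add atoms: trifluoromethanesulfonic anhydride, O=S(=O)(OS(=O)(=O)C(F)(F)F)C(F)(F)F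
Why: O-Sulfonylation of the phenol turns the natural salicylate oxygen site into an electron-poor coupling electrophile, and the pyridine buffer protects the ketal.

Step 14
Reactants: 14 (3S,6'R)-6,8-bis(benzyloxy)-5-hydroxy-6'-methyl-3',4',5',6'-tetrahydrospiro[isochromane-3,2'-pyran]-1-one; 20 benzyl 4-methoxy-2-[(2-pentyl-1,3-dioxolan-2-yl)methyl]-6-(trifluoromethylsulfonyloxy)benzoate
Product: 21 benzyl 2-{[(3S,6'R)-6,8-bis(benzyloxy)-6'-methyl-1-oxo-3',4',5',6'-tetrahydrospiro[isochromane-3,2'-pyran]-5-yl]oxy}-4-methoxy-6-[(2-pentyl-1,3-dioxolan-2-yl)methyl]benzoate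
Conditions: Pd(OAc)2 (5 mol %), tBuXPhos (10 mol %), K3PO4, toluene, 100 °C
Reagents that add atoms: none
Why: Buchwald–Hartwig diaryl ether synthesis, in which the ortho-ester triflate favours oxidative addition and C–O reductive elimination, the bulky di-tert-butyl biaryl phosphine is the ligand class made for ortho-substituted phenols, and 14 offers only one free OH.

Step 15
Reactants: 21 the diaryl ether of step 14
Product: 22 2-{[(3S,6'R)-6,8-dihydroxy-6'-methyl-1-oxo-3',4',5',6'-tetrahydrospiro[isochromane-3,2'-pyran]-5-yl]oxy}-4-methoxy-6-[(2-pentyl-1,3-dioxolan-2-yl)methyl]benzoic acid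
Conditions: H2 (1 atm), Pd/C (10 wt %), EtOAc–EtOH, 23 °C
Reagents that add atoms: none
Why: Catalytic hydrogenolysis removes both benzyl ethers and the benzyl ester at once under neutral conditions that leave the two ketals, the lactone and the diaryl ether untouched.

Step 16
Reactants: 22 the seco acid of step 15
Product: 23 depsidone ketal: the seven-membered lactone of 22 between the ring-A carboxyl group and O-6 of ring B (8-OH free, dioxolane intact, 3S,6'R)
Conditions: DCC (1.3 equiv), DMAP (10 mol %), CH2Cl2 (2 mM), 0 to 23 °C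
Reagents that add atoms: none
Why: Carbodiimide (Steglich-type) lactonisation, the classical depsidone ring closure, in which only the 6-OH next to the ether bridge can reach the activated carboxyl, the 8-OH is chelated and remote, and the ketal blocks enol lactone formation on ring A.

Step 17
Reactants: 23 depsidone ketal
Product: 24 target CNP0301127.1: 23 with the dioxolane replaced by the ketone of the 2-oxoheptyl side chain, (3S,6'R)
Conditions: 0.5 M HCl, THF–H2O, 23 °C
Reagents that add atoms: water, O
Why: Acid-catalysed dioxolane hydrolysis; the spiroketal already sits at its thermodynamic minimum, so any reversible opening should return the same 3S isomer, and C-6' is not involved.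

**Compound list**
1 | methyl 2,4-dihydroxy-6-methylbenzoate | COC(=O)c1c(C)cc(O)cc1O | starting material
2 | methyl 2,4-bis(benzyloxy)-6-methylbenzoate | COC(=O)c1c(C)cc(OCc2ccccc2)cc1OCc1ccccc1 | intermediate
3 | ethyl 2-(2-methyl-1,3-dioxolan-2-yl)acetate | CCOC(=O)CC1(C)OCCO1 | starting material
4 | N-methoxy-N-methyl-2-(2-methyl-1,3-dioxolan-2-yl)acetamide | CON(C)C(=O)CC1(C)OCCO1 | intermediate
5 | methyl 2,4-bis(benzyloxy)-6-[3-(2-methyl-1,3-dioxolan-2-yl)-2-oxopropyl]benzoate | COC(=O)c1c(CC(=O)CC2(C)OCCO2)cc(OCc2ccccc2)cc1OCc1ccccc1 | intermediate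
6 | methyl 2,4-bis(benzyloxy)-6-(2,4-dioxopentyl)benzoate | COC(=O)c1c(CC(=O)CC(C)=O)cc(OCc2ccccc2)cc1OCc1ccccc1 | intermediate
7 | ethylene | C=C | starting material
8 | methyl 2-[(2-acetyl-1-hydroxycyclobutyl)methyl]-4,6-bis(benzyloxy)benzoate (stereoisomer mixture, not isolated) | COC(=O)c1c(CC2(O)CCC2C(C)=O)cc(OCc2ccccc2)cc1OCc1ccccc1 | intermediate
9 | methyl 2,4-bis(benzyloxy)-6-(2,6-dioxoheptyl)benzoate | COC(=O)c1c(CC(=O)CCCC(C)=O)cc(OCc2ccccc2)cc1OCc1ccccc1 | intermediate
10 | methyl 2,4-bis(benzyloxy)-6-[(6R)-6-hydroxy-2-oxoheptyl]benzoate | COC(=O)c1c(CC(=O)CCC[C@@H](C)O)cc(OCc2ccccc2)cc1OCc1ccccc1 | intermediate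
11 | (3S,6'R)-6,8-bis(benzyloxy)-6'-methyl-3',4',5',6'-tetrahydrospiro[isochromane-3,2'-pyran]-1-one | C(c1ccccc1)Oc1cc(OCc2ccccc2)c2c(c1)C[C@]1(CCC[C@@H](C)O1)OC2=O | intermediate
12 | 5-bromo derivative of 11 | C(c1ccccc1)Oc1cc(OCc2ccccc2)c2c(c1Br)C[C@]1(CCC[C@@H](C)O1)OC2=O | intermediate
13 | 5-(4,4,5,5-tetramethyl-1,3,2-dioxaborolan-2-yl) derivative of 11 (not isolated) | C(c1ccccc1)Oc1cc(OCc2ccccc2)c2c(c1B1OC(C)(C)C(C)(C)O1)C[C@]1(CCC[C@@H](C)O1)OC2=O | intermediate
14 | 5-hydroxy derivative of 11 | C(c1ccccc1)Oc1cc(OCc2ccccc2)c2c(c1O)C[C@]1(CCC[C@@H](C)O1)OC2=O | intermediate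
15 | 2-hydroxy-4-methoxy-6-methylbenzoic acid | COc1cc(C)c(C(=O)O)c(O)c1 | starting material
16 | benzyl 2-hydroxy-4-methoxy-6-methylbenzoate | COc1cc(C)c(C(=O)OCc2ccccc2)c(O)c1 | intermediate
17 | N-methoxy-N-methylhexanamide | CCCCCC(=O)N(C)OC | starting material
18 | benzyl 2-hydroxy-4-methoxy-6-(2-oxoheptyl)benzoate | CCCCCC(=O)Cc1cc(OC)cc(O)c1C(=O)OCc1ccccc1 | intermediate
19 | benzyl 2-hydroxy-4-methoxy-6-[(2-pentyl-1,3-dioxolan-2-yl)methyl]benzoate | CCCCCC1(Cc2cc(OC)cc(O)c2C(=O)OCc2ccccc2)OCCO1 | intermediate
20 | benzyl 4-methoxy-2-[(2-pentyl-1,3-dioxolan-2-yl)methyl]-6-(trifluoromethylsulfonyloxy)benzoate | CCCCCC1(Cc2cc(OC)cc(OS(=O)(=O)C(F)(F)F)c2C(=O)OCc2ccccc2)OCCO1 | intermediate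
21 | diaryl ether of 14 and 20 | CCCCCC1(Cc2cc(OC)cc(Oc3c(OCc4ccccc4)cc(OCc4ccccc4)c4c3C[C@]3(CCC[C@@H](C)O3)OC4=O)c2C(=O)OCc2ccccc2)OCCO1 | intermediate
22 | seco acid (free carboxyl, 6-OH and 8-OH) | CCCCCC1(Cc2cc(OC)cc(Oc3c(O)cc(O)c4c3C[C@]3(CCC[C@@H](C)O3)OC4=O)c2C(=O)O)OCCO1 | intermediate
23 | depsidone ketal | CCCCCC1(Cc2cc(OC)cc3c2C(=O)Oc2cc(O)c4c(c2O3)C[C@]2(CCC[C@@H](C)O2)OC4=O)OCCO1 | intermediate
24 | CNP0301127.1 | CCCCCC(=O)Cc1cc(OC)cc2c1C(=O)Oc1cc(O)c3c(c1O2)C[C@]1(CCC[C@@H](C)O1)OC3=O | target

**Step count:** 17 steps in total.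
**Longest linear sequence:** 12 steps (steps 1, 3 to 9 and 14 to 17).

**Steps most likely to fail**

**Step 5.**
- Risk: the benzoate chromophore may act as an inner filter. Capture of the short-lived excited enol by ethylene may be slow. Prolonged irradiation may cause α-cleavage photolysis at the benzylic ketone of the product.
- Fallback: the photochemistry is given up and the five-carbon chain is brought in ready-made. Commercial ethyl 5-oxohexanoate is ketalised (ethylene glycol, TsOH, toluene, reflux) to ethyl 4-(2-methyl-1,3-dioxolan-2-yl)butanoate F1.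
- Toluate 2 is deprotonated laterally with LiN(iPr)2 (2.2 equiv, THF, −78 °C) and acylated with F1 to methyl 2,4-bis(benzyloxy)-6-[5-(2-methyl-1,3-dioxolan-2-yl)-2-oxopentyl]benzoate F2. Mild aqueous acid then frees the methyl ketone.
- The fallback sets out from 2 and comes back to the route at 9.

**Step 14.**
- Risk: the di-ortho-substituted phenoxide may bind slowly to palladium. This would leave room for sulfonyl transfer from the triflate to the phenoxide and for reduction of the electrophile.
- Fallback: the bond is made instead by an oxidative copper-mediated Chan–Lam coupling at room temperature. Triflate 20 is borylated with B2(OH)4 (Pd(OAc)2, XPhos, KOAc, EtOH, 80 °C) to 2-(benzyloxycarbonyl)-5-methoxy-3-[(2-pentyl-1,3-dioxolan-2-yl)methyl]phenylboronic acid F3.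
- F3 is then coupled with phenol 14 (Cu(OAc)2, pyridine, 4 Å MS, air, CH2Cl2, 23 °C).
- The fallback sets out from 20 and 14 and comes back at 21.

**Step 6.**
- Risk: the large lipophilic substrate may be poorly taken up by the enzyme in the aqueous medium. Slow aldol cyclisation of the 1,5-diketone could also occur during long incubation.
- Fallback: C-6' is taken from the chiral pool instead of being created by reduction. Toluate 2 is deprotonated laterally (LiN(iPr)2, THF, −78 °C) and added to commercial (R)-6-methyltetrahydro-2H-pyran-2-one, whose ring opening gives the δ-hydroxy ketone directly.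
- The fallback sets out from 2, comes back at 10 and makes no compound outside the list (F0).

**Further compounds**
F1 | step 5 | ethyl 4-(2-methyl-1,3-dioxolan-2-yl)butanoate | CCOC(=O)CCCC1(C)OCCO1
F2 | step 5 | methyl 2,4-bis(benzyloxy)-6-[5-(2-methyl-1,3-dioxolan-2-yl)-2-oxopentyl]benzoate | COC(=O)c1c(CC(=O)CCCC2(C)OCCO2)cc(OCc2ccccc2)cc1OCc1ccccc1
F3 | step 14 | 2-(benzyloxycarbonyl)-5-methoxy-3-[(2-pentyl-1,3-dioxolan-2-yl)methyl]phenylboronic acid | CCCCCC1(Cc2cc(OC)cc(B(O)O)c2C(=O)OCc2ccccc2)OCCO1
F0 | step 6 | none | none
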